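Everything rests on assembling ring B rather than substituting it. The feature exploited is its crowded C1′–C6′ edge. C6′ holds a 1,1-dimethylallyl group directly next to the aryl–C2 link, and neither neighbour of C6′ is oxygenated, which rules out a Claisen-type transfer. A thermal [4+2] cycloaddition joins symmetric 2,3-bis(trimethylsilyloxy)butadiene, carrying O3′ and O4′ as silyl enol ethers, to methyl 4,4-dimethylhex-5-en-2-ynoate. The alkyne carbons of the ynoate already bear the quaternary carbon and the future C2 (as ester). This makes C1′–C2′ and C5′–C6′ and closes the carbocycle in one operation. Dehydrogenation, pyran closure at the free C2′, acylation of the ring A ketone and a C3 oxygenation, required because the target is a flavonol, finish the route.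

Key step: step 6

Remark: the target has no stereocentre and no stereodefined double bond, so all SMILES carry no stereodescriptors. Flavonoid numbering is used (C2–C8a for rings C and A, primed numbers for ring B).

Step 1
Reactants: 1 1-chloro-3-methylbut-2-ene (prenyl chloride)
Product: 3 2,2-dimethylbut-3-en-1-ol, via prenylmagnesium chloride 2 (not isolated)
Conditions: Mg turnings (excess), THF, 0–10 °C, slow addition; dry paraformaldehyde, 0 °C → rt; cold 1 M HCl work-up
Reagents that add atoms: formaldehyde (from paraformaldehyde), C=O; magnesium, [Mg] (stays only in 2)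
Why: Allylic Grignard reagents add to aldehydes through a cyclic SE2′ transition state at their more substituted terminus, so formaldehyde should be attacked by the tertiary carbon, which sets the quaternary carbon with its vinyl group at the outset (Grignard addition with allylic transposition).

Step 2
Reactants: 3 2,2-dimethylbut-3-en-1-ol
Product: 4 2,2-dimethylbut-3-enal
Conditions: Dess–Martin periodinane (1.1 equiv), CH2Cl2, 0 °C → rt; filtered through silica and kept as CH2Cl2 solution
Reagents that add atoms: none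
Why: Dess–Martin oxidation of a neopentyl-type primary alcohol stops at the non-enolisable aldehyde, which is volatile and is therefore carried on in solution.

Step 3
Reactants: 4 2,2-dimethylbut-3-enal
Product: 5 1,1-dibromo-3,3-dimethylpenta-1,4-diene
Conditions: CBr4, PPh3 (2 equiv per CBr4), CH2Cl2, 0 °C
Reagents that add atoms: tetrabromomethane, BrC(Br)(Br)Br
Why: The Ramirez dibromo-olefination (first half of the Corey–Fuchs sequence) works on α-quaternary aldehydes of the pivalaldehyde type and turns the volatile aldehyde into a compound that is easy to handle.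

Step 4
Reactants: 5 1,1-dibromo-3,3-dimethylpenta-1,4-diene
Product: 7 methyl 4,4-dimethylhex-5-en-2-ynoate, via lithium acetylide 6 (not isolated)
Conditions: n-BuLi (2.1 equiv), THF, −78 → 0 °C; ClCO2Me, −78 °C → rt
Reagents that add atoms: methyl chloroformate, COC(=O)Cl; n-butyllithium, [Li]CCCC (lithium stays only in 6)
Why: In the second half of the Corey–Fuchs sequence, bromine–lithium exchange, loss of LiBr with hydrogen migration and deprotonation give the acetylide, which is methoxycarbonylated in the same flask so that the very volatile free enyne is never isolated.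

Step 5
Reactants: 8 butane-2,3-dione
Product: 9 2,3-bis(trimethylsilyloxy)buta-1,3-diene
Conditions: Me3SiOTf (2.2 equiv), Et3N (2.5 equiv), Et2O, 0 °C → rt; distillation
Reagents that add atoms: trimethylsilyl trifluoromethanesulfonate, C[Si](C)(C)OS(=O)(=O)C(F)(F)F
Why: Double soft enolisation and O-silylation of the 1,2-diketone (silyl triflate/amine method) is the standard access to this diene.

Step 6
Reactants: 7 methyl 4,4-dimethylhex-5-en-2-ynoate; 9 2,3-bis(trimethylsilyloxy)buta-1,3-diene
Product: 10 methyl 2-(2-methylbut-3-en-2-yl)-4,5-bis(trimethylsilyloxy)cyclohexa-1,4-diene-1-carboxylate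
Conditions: 9 (3 equiv), neat, BHT (1 mol %), base-washed sealed tube under Ar, 150–160 °C, 48 h; excess 9 removed in vacuo
Reagents that add atoms: none
Why: The two silyloxy groups raise the diene HOMO and the ester lowers the alkyne LUMO, so the partners should combine in a concerted, suprafacial Diels–Alder reaction of normal electron demand that forms both σ bonds (C1′–C2′ and C5′–C6′) in a single event. The closest known reaction type is the cycloaddition of 2,3-bis(silyloxy)butadienes to acetylenic esters such as propiolates and acetylenedicarboxylates, whose adducts are dehydrogenated to catechols. The six-membered carbocycle is closed intermolecularly in the [4+2] mode, all four diene carbons and both alkyne carbons becoming ring atoms. No stereocentre is created, because the adduct is a 1,4-cyclohexadiene whose ring carbons are sp2 or CH2 only. The step needs chemoselectivity alone: the ester-conjugated alkyne must react and the isolated vinyl group must not, which the lack of any activation at the vinyl group secures, and orientation is no issue because the diene is symmetric. The tert-alkyl group slows the addition, which is answered by neat reagents, excess diene, a radical inhibitor and high temperature, conditions under which 7, a 1,4-enyne without a sigmatropic or ene outlet, should persist.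

Step 7
Reactants: 10 methyl 2-(2-methylbut-3-en-2-yl)-4,5-bis(trimethylsilyloxy)cyclohexa-1,4-diene-1-carboxylate
Product: 12 methyl 4,5-dihydroxy-2-(2-methylbut-3-en-2-yl)benzoate, via bis(silyloxy)benzoate 11 (not isolated)
Conditions: DDQ (1.0 equiv), toluene, 0 °C → rt, hydroquinone filtered off; then MeOH, citric acid (cat.), rt, under Ar
Reagents that add atoms: none
Why: Hydride abstraction by DDQ from a doubly allylic CH2 next to a silyl enol ether and proton loss aromatise the 1,4-diene (quinone dehydrogenation), the silyl ethers shielding the nascent catechol from over-oxidation until the oxidant is gone, after which mild methanolysis frees both phenols.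

Step 8
Reactants: 12 methyl 4,5-dihydroxy-2-(2-methylbut-3-en-2-yl)benzoate
Product: 13 methyl 5-hydroxy-4-(methoxymethoxy)-2-(2-methylbut-3-en-2-yl)benzoate
Conditions: MOMCl (1.0 equiv), K2CO3 (1.0 equiv), acetone, 0 °C, under Ar
Reagents that add atoms: chloromethyl methyl ether, COCCl
Why: This is a selective Williamson-type mono-etherification of a catechol at its more acidic phenol, since O4′ is para to the ester and meta to the alkyl donor whereas O3′ is meta to the ester and para to the donor, so one equivalent of weak base should ionise mainly O4′–H.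

Step 9
Reactants: 13 methyl 5-hydroxy-4-(methoxymethoxy)-2-(2-methylbut-3-en-2-yl)benzoate; 14 3-chloro-3-methylbut-1-yne
Product: 15 methyl 4-(methoxymethoxy)-2-(2-methylbut-3-en-2-yl)-5-[(2-methylbut-3-yn-2-yl)oxy]benzoate
Conditions: 14 (1.5 equiv), DBU, CuCl2·2H2O (1 mol %), MeCN, 0 °C
Reagents that add atoms: none
Why: Copper-catalysed O-alkylation of phenols by tertiary propargylic chlorides forms hindered aryl 1,1-dimethylpropargyl ethers at 0 °C, conditions harmless to the ester, the MOM ether and the vinyl group.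

Step 10
Reactants: 15 methyl 4-(methoxymethoxy)-2-(2-methylbut-3-en-2-yl)-5-[(2-methylbut-3-yn-2-yl)oxy]benzoate
Product: 16 methyl 8-(methoxymethoxy)-2,2-dimethyl-6-(2-methylbut-3-en-2-yl)-2H-chromene-5-carboxylate
Conditions: o-xylene, BHT (cat.), 140 °C
Reagents that add atoms: none
Why: Aromatic propargyl Claisen rearrangement followed by 1,5-hydrogen shift and oxa-6π electrocyclisation gives the 2,2-dimethylchromene, and because C4′ is blocked by OMOM the only ortho carbon that can rearomatise is C2′, which fixes the ring fusion of the target.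

Step 11
Reactants: 16 methyl 8-(methoxymethoxy)-2,2-dimethyl-6-(2-methylbut-3-en-2-yl)-2H-chromene-5-carboxylate
Product: 17 8-(methoxymethoxy)-2,2-dimethyl-6-(2-methylbut-3-en-2-yl)-2H-chromene-5-carboxylic acid
Conditions: NaSEt (3 equiv), DMF, 70 °C; cold 0.5 M HCl to pH 4
Reagents that add atoms: none
Why: The ester carbonyl sits between the tert-alkyl group and the chromene C4–H and would resist saponification, so the acid is released by SN2 attack of thiolate on the O-methyl carbon (nucleophilic ester dealkylation), which leaves the aryl MOM ether and the alkenes alone.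

Step 12
Reactants: 18 1-(2,4,6-trihydroxyphenyl)ethan-1-one; 1 1-chloro-3-methylbut-2-ene
Product: 19 1-[2,4,6-trihydroxy-3-(3-methylbut-2-en-1-yl)phenyl]ethan-1-one
Conditions: 1 (0.9 equiv), KOH, H2O, 0 °C → rt
Reagents that add atoms: none
Why: C-Alkylation of the ambident phloroglucinol-type phenolate in water is known for this ketone, the two free ring carbons are equivalent, and keeping the chloride limiting restrains double prenylation.

Step 13
Reactants: 19 1-[2,4,6-trihydroxy-3-(3-methylbut-2-en-1-yl)phenyl]ethan-1-one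
Product: 20 1-[2-hydroxy-4,6-bis(methoxymethoxy)-3-(3-methylbut-2-en-1-yl)phenyl]ethan-1-one
Conditions: MOMCl (2.1 equiv), i-Pr2NEt, CH2Cl2, 0 °C → rt
Reagents that add atoms: chloromethyl methyl ether, COCCl
Why: In this Williamson-type etherification the non-chelated 4-OH reacts first and, of the two chelated phenols, the open 6-OH reacts before the 2-OH wedged between acetyl and prenyl groups, which leaves free exactly the oxygen that becomes O1 next to C8.

Step 14
Reactants: 17 8-(methoxymethoxy)-2,2-dimethyl-6-(2-methylbut-3-en-2-yl)-2H-chromene-5-carboxylic acid; 20 1-[2-hydroxy-4,6-bis(methoxymethoxy)-3-(3-methylbut-2-en-1-yl)phenyl]ethan-1-one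
Product: 23 1-[2-hydroxy-4,6-bis(methoxymethoxy)-3-(3-methylbut-2-en-1-yl)phenyl]-3-[8-(methoxymethoxy)-2,2-dimethyl-6-(2-methylbut-3-en-2-yl)-2H-chromen-5-yl]propane-1,3-dione, via acid chloride 21 (not isolated), via dilithio ketone 22 (not isolated)
Conditions: (a) 17, 1-chloro-N,N,2-trimethylprop-1-en-1-amine, CH2Cl2, 0 °C → rt, evaporate; (b) 20, LiN(SiMe3)2 (3.2 equiv), THF, −78 → −10 °C, then 21 in THF, −78 °C → rt; AcOH quench
Reagents that add atoms: 1-chloro-N,N,2-trimethylprop-1-en-1-amine, CC(C)=C(Cl)N(C)C (chlorine stays only in 21); lithium hexamethyldisilazide, [Li]N([Si](C)(C)C)[Si](C)(C)C (lithium stays only in 22)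
Why: Direct C-acylation of the lithium dianion of an o-hydroxyacetophenone by an aroyl chloride (one-flask variant of the Baker–Venkataraman route) gives the 1,3-diketone, a third equivalent of base taking up its acidic proton, and the neutral chloroenamine makes the acid chloride without HCl so that the MOM ether survives.

Step 15
Reactants: 23 the 1,3-diketone of step 14
Product: 24 5,7-bis(methoxymethoxy)-2-[8-(methoxymethoxy)-2,2-dimethyl-6-(2-methylbut-3-en-2-yl)-2H-chromen-5-yl]-8-(3-methylbut-2-en-1-yl)-4H-chromen-4-one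
Conditions: NaOAc, glacial AcOH, 90 °C
Reagents that add atoms: none
Why: Cyclodehydration of an o-hydroxyaryl 1,3-diketone (six-ring hemiketal formation and loss of water) proceeds in buffered acetic acid, a medium too weak to cleave aryl MOM ethers quickly or to protonate the alkenes, and as only the 2-OH is free, O1 ends up next to the prenylated C8.

Step 16
Reactants: 24 the tris-MOM flavone of step 15
Product: 27 3-hydroxy-5,7-bis(methoxymethoxy)-2-[8-(methoxymethoxy)-2,2-dimethyl-6-(2-methylbut-3-en-2-yl)-2H-chromen-5-yl]-8-(3-methylbut-2-en-1-yl)-4H-chromen-4-one, via 3-lithioflavone 25 (not isolated), via C3 dimethyl boronate 26 (not isolated)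
Conditions: LiN(i-Pr)2 (1.5 equiv), THF, −78 °C; B(OMe)3, −78 → 0 °C; AcOH, 30% H2O2, 0 °C → rt
Reagents that add atoms: hydrogen peroxide, OO; trimethyl borate, COB(OC)OC (boron stays only in 26); lithium diisopropylamide, [Li]N(C(C)C)C(C)C (lithium stays only in 25)
Why: Flavones are deprotonated at C3 by the lithium amide at −78 °C with the lithium held by the C4 carbonyl oxygen, and borate trapping followed by peroxide oxidation (lithiation–borylation–oxidation) installs the flavonol oxygen without an electrophilic oxidant that would epoxidise the three alkenes.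

Step 17
Reactants: 27 the tris-MOM flavonol of step 16
Product: 28 3,5,7-trihydroxy-2-[8-hydroxy-2,2-dimethyl-6-(2-methylbut-3-en-2-yl)-2H-chromen-5-yl]-8-(3-methylbut-2-en-1-yl)-4H-chromen-4-one (target)
Conditions: 2 M HCl, MeOH–THF, 45 °C, short reaction time
Reagents that add atoms: none
Why: Acid-catalysed acetal exchange with methanol removes all three MOM groups under conditions commonly tolerated by C-prenyl phenols and 2,2-dimethylchromenes, moderate temperature and short time guarding against chroman formation between 7-OH and the 8-prenyl group.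

Compound list
1 | 1-chloro-3-methylbut-2-ene | CC(C)=CCCl | starting material
2 | (3-methylbut-2-en-1-yl)magnesium chloride | CC(C)=CC[Mg]Cl | intermediate
3 | 2,2-dimethylbut-3-en-1-ol | C=CC(C)(C)CO | intermediate
4 | 2,2-dimethylbut-3-enal | C=CC(C)(C)C=O | intermediate
5 | 1,1-dibromo-3,3-dimethylpenta-1,4-diene | C=CC(C)(C)C=C(Br)Br | intermediate
6 | (3,3-dimethylpent-4-en-1-yn-1-yl)lithium | [Li]C#CC(C)(C)C=C | intermediate
7 | methyl 4,4-dimethylhex-5-en-2-ynoate | COC(=O)C#CC(C)(C)C=C | intermediate
8 | butane-2,3-dione | CC(=O)C(C)=O | starting material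
9 | 2,3-bis(trimethylsilyloxy)buta-1,3-diene | C=C(O[Si](C)(C)C)C(=C)O[Si](C)(C)C | intermediate
10 | methyl 2-(2-methylbut-3-en-2-yl)-4,5-bis(trimethylsilyloxy)cyclohexa-1,4-diene-1-carboxylate | COC(=O)C1=C(C(C)(C)C=C)CC(O[Si](C)(C)C)=C(O[Si](C)(C)C)C1 | intermediate
11 | methyl 2-(2-methylbut-3-en-2-yl)-4,5-bis(trimethylsilyloxy)benzoate | COC(=O)c1cc(O[Si](C)(C)C)c(O[Si](C)(C)C)cc1C(C)(C)C=C | intermediate
12 | methyl 4,5-dihydroxy-2-(2-methylbut-3-en-2-yl)benzoate | COC(=O)c1cc(O)c(O)cc1C(C)(C)C=C | intermediate
13 | methyl 5-hydroxy-4-(methoxymethoxy)-2-(2-methylbut-3-en-2-yl)benzoate | COC(=O)c1cc(O)c(OCOC)cc1C(C)(C)C=C | intermediate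
14 | 3-chloro-3-methylbut-1-yne | C#CC(C)(C)Cl | starting material
15 | methyl 4-(methoxymethoxy)-2-(2-methylbut-3-en-2-yl)-5-[(2-methylbut-3-yn-2-yl)oxy]benzoate | COC(=O)c1cc(OC(C)(C)C#C)c(OCOC)cc1C(C)(C)C=C | intermediate
16 | methyl 8-(methoxymethoxy)-2,2-dimethyl-6-(2-methylbut-3-en-2-yl)-2H-chromene-5-carboxylate | COC(=O)c1c(C(C)(C)C=C)cc(OCOC)c2OC(C)(C)C=Cc12 | intermediate
17 | 8-(methoxymethoxy)-2,2-dimethyl-6-(2-methylbut-3-en-2-yl)-2H-chromene-5-carboxylic acid | OC(=O)c1c(C(C)(C)C=C)cc(OCOC)c2OC(C)(C)C=Cc12 | intermediate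
18 | 1-(2,4,6-trihydroxyphenyl)ethan-1-one | CC(=O)c1c(O)cc(O)cc1O | starting material
19 | 1-[2,4,6-trihydroxy-3-(3-methylbut-2-en-1-yl)phenyl]ethan-1-one | CC(=O)c1c(O)cc(O)c(CC=C(C)C)c1O | intermediate
20 | 1-[2-hydroxy-4,6-bis(methoxymethoxy)-3-(3-methylbut-2-en-1-yl)phenyl]ethan-1-one | CC(=O)c1c(O)c(CC=C(C)C)c(OCOC)cc1OCOC | intermediate
21 | 8-(methoxymethoxy)-2,2-dimethyl-6-(2-methylbut-3-en-2-yl)-2H-chromene-5-carbonyl chloride | ClC(=O)c1c(C(C)(C)C=C)cc(OCOC)c2OC(C)(C)C=Cc12 | intermediate
22 | dilithium enolate-phenolate of 20 | [Li]OC(=C)c1c(O[Li])c(CC=C(C)C)c(OCOC)cc1OCOC | intermediate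
23 | 1-[2-hydroxy-4,6-bis(methoxymethoxy)-3-(3-methylbut-2-en-1-yl)phenyl]-3-[8-(methoxymethoxy)-2,2-dimethyl-6-(2-methylbut-3-en-2-yl)-2H-chromen-5-yl]propane-1,3-dione | COCOc1cc(OCOC)c(C(=O)CC(=O)c2c(C(C)(C)C=C)cc(OCOC)c3OC(C)(C)C=Cc23)c(O)c1CC=C(C)C | intermediate
24 | 5,7-bis(methoxymethoxy)-2-[8-(methoxymethoxy)-2,2-dimethyl-6-(2-methylbut-3-en-2-yl)-2H-chromen-5-yl]-8-(3-methylbut-2-en-1-yl)-4H-chromen-4-one | COCOc1cc(OCOC)c2c(=O)cc(-c3c(C(C)(C)C=C)cc(OCOC)c4OC(C)(C)C=Cc34)oc2c1CC=C(C)C | intermediate
25 | 3-lithio derivative of 24 | COCOc1cc(OCOC)c2c(=O)c([Li])c(-c3c(C(C)(C)C=C)cc(OCOC)c4OC(C)(C)C=Cc34)oc2c1CC=C(C)C | intermediate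
26 | dimethyl boronate of 24 at C3 | COCOc1cc(OCOC)c2c(=O)c(B(OC)OC)c(-c3c(C(C)(C)C=C)cc(OCOC)c4OC(C)(C)C=Cc34)oc2c1CC=C(C)C | intermediate
27 | 3-hydroxy-5,7-bis(methoxymethoxy)-2-[8-(methoxymethoxy)-2,2-dimethyl-6-(2-methylbut-3-en-2-yl)-2H-chromen-5-yl]-8-(3-methylbut-2-en-1-yl)-4H-chromen-4-one | COCOc1cc(OCOC)c2c(=O)c(O)c(-c3c(C(C)(C)C=C)cc(OCOC)c4OC(C)(C)C=Cc34)oc2c1CC=C(C)C | intermediate
28 | 3,5,7-trihydroxy-2-[8-hydroxy-2,2-dimethyl-6-(2-methylbut-3-en-2-yl)-2H-chromen-5-yl]-8-(3-methylbut-2-en-1-yl)-4H-chromen-4-one (CNP0241222.0) | C=CC(C)(C)c1cc(O)c2c(c1-c1oc3c(CC=C(C)C)c(O)cc(O)c3c(=O)c1O)C=CC(C)(C)O2 | target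

Total step count: 17. Longest linear sequence: 14 steps (1–4, 6–11, 14–17).

Steps most likely to fail

**Step 6.** Addition to the alkyne carbon shielded by the quaternary centre may be so slow that thermal oligomerisation and adventitious desilylation of the diene win.
- The fallback keeps the disconnection but activates the alkyne more strongly. It sets out from 5.
- Acetylide 6 is generated as in step 4 but quenched with DMF, which should give 4,4-dimethylhex-5-en-2-ynal F1.
- The formyl group lowers the LUMO well below that of the ester. Diene 9 should therefore add in toluene at about 80–100 °C to give 2-(2-methylbut-3-en-2-yl)-4,5-bis(trimethylsilyloxy)cyclohexa-1,4-diene-1-carbaldehyde F2.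
- DDQ should then give 2-(2-methylbut-3-en-2-yl)-4,5-bis(trimethylsilyloxy)benzaldehyde F3. Methanolysis should give 4,5-dihydroxy-2-(2-methylbut-3-en-2-yl)benzaldehyde F4.
- The operations of steps 8–10 are repeated. MOMCl and K2CO3 lead to 5-hydroxy-4-(methoxymethoxy)-2-(2-methylbut-3-en-2-yl)benzaldehyde F5. Here the small, more nearly coplanar formyl group should also sharpen the preference for O4′.
- Compound 14 with DBU and CuCl2·2H2O leads to 4-(methoxymethoxy)-2-(2-methylbut-3-en-2-yl)-5-[(2-methylbut-3-yn-2-yl)oxy]benzaldehyde F6. Heating leads to 8-(methoxymethoxy)-2,2-dimethyl-6-(2-methylbut-3-en-2-yl)-2H-chromene-5-carbaldehyde F7.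
- Pinnick oxidation (NaClO2, NaH2PO4, 2-methylbut-2-ene, t-BuOH–H2O) comes back to the route at 17. Step 11 falls away and the step count is unchanged.

**Step 8.** The neighbouring tert-alkyl group twists the ester out of conjugation. The acidity gap between the two phenols may then be small, giving poor site discrimination and double protection.
- The fallback inverts the order and uses nucleophilicity instead of acidity. It sets out from 12.
- NaH (2.1 equiv) in DMF at 0 °C should give the disodium catecholate F8. Its less stabilised oxygen, O3′ (para to the alkyl donor), is the more reactive.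
- One equivalent of 14 (KI cat., 50 °C) should therefore give methyl 4-hydroxy-2-(2-methylbut-3-en-2-yl)-5-[(2-methylbut-3-yn-2-yl)oxy]benzoate F9.
- MOMCl with i-Pr2NEt then caps the only remaining phenol, and the route is rejoined at 15.

**Step 14.** Attack of the enolate on the acyl chloride flanked on both sides may be too slow, so that proton transfer, O-acylation or attack by the excess amide base takes over.
- The fallback lowers the electrophile to the aldehyde level, where the carbonyl carbon is far more open. It sets out from 16.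
- LiAlH4 in THF should give [8-(methoxymethoxy)-2,2-dimethyl-6-(2-methylbut-3-en-2-yl)-2H-chromen-5-yl]methanol F10.
- MnO2 in CH2Cl2 should give 8-(methoxymethoxy)-2,2-dimethyl-6-(2-methylbut-3-en-2-yl)-2H-chromene-5-carbaldehyde F7, the aldehyde already met above.
- Addition of F7 to dianion 22 at −78 °C followed by an AcOH quench should give racemic 3-hydroxy-1-[2-hydroxy-4,6-bis(methoxymethoxy)-3-(3-methylbut-2-en-1-yl)phenyl]-3-[8-(methoxymethoxy)-2,2-dimethyl-6-(2-methylbut-3-en-2-yl)-2H-chromen-5-yl]propan-1-one F11.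
- Oxidation of its benzylic carbinol with Dess–Martin periodinane erases the transient stereocentre and comes back to the route at 23.

Further compounds
F1 | step 6 | 4,4-dimethylhex-5-en-2-ynal | O=CC#CC(C)(C)C=C
F2 | step 6 | 2-(2-methylbut-3-en-2-yl)-4,5-bis(trimethylsilyloxy)cyclohexa-1,4-diene-1-carbaldehyde | O=CC1=C(C(C)(C)C=C)CC(O[Si](C)(C)C)=C(O[Si](C)(C)C)C1
F3 | step 6 | 2-(2-methylbut-3-en-2-yl)-4,5-bis(trimethylsilyloxy)benzaldehyde | O=Cc1cc(O[Si](C)(C)C)c(O[Si](C)(C)C)cc1C(C)(C)C=C
F4 | step 6 | 4,5-dihydroxy-2-(2-methylbut-3-en-2-yl)benzaldehyde | O=Cc1cc(O)c(O)cc1C(C)(C)C=C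
F5 | step 6 | 5-hydroxy-4-(methoxymethoxy)-2-(2-methylbut-3-en-2-yl)benzaldehyde | O=Cc1cc(O)c(OCOC)cc1C(C)(C)C=C
F6 | step 6 | 4-(methoxymethoxy)-2-(2-methylbut-3-en-2-yl)-5-[(2-methylbut-3-yn-2-yl)oxy]benzaldehyde | O=Cc1cc(OC(C)(C)C#C)c(OCOC)cc1C(C)(C)C=C
F7 | step 6 | 8-(methoxymethoxy)-2,2-dimethyl-6-(2-methylbut-3-en-2-yl)-2H-chromene-5-carbaldehyde | O=Cc1c(C(C)(C)C=C)cc(OCOC)c2OC(C)(C)C=Cc12
F8 | step 8 | disodium 4-(methoxycarbonyl)-5-(2-methylbut-3-en-2-yl)benzene-1,2-diolate | COC(=O)c1cc([O-])c([O-])cc1C(C)(C)C=C.[Na+].[Na+]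
F9 | step 8 | methyl 4-hydroxy-2-(2-methylbut-3-en-2-yl)-5-[(2-methylbut-3-yn-2-yl)oxy]benzoate | COC(=O)c1cc(OC(C)(C)C#C)c(O)cc1C(C)(C)C=C
F10 | step 14 | [8-(methoxymethoxy)-2,2-dimethyl-6-(2-methylbut-3-en-2-yl)-2H-chromen-5-yl]methanol | OCc1c(C(C)(C)C=C)cc(OCOC)c2OC(C)(C)C=Cc12
F11 | step 14 | 3-hydroxy-1-[2-hydroxy-4,6-bis(methoxymethoxy)-3-(3-methylbut-2-en-1-yl)phenyl]-3-[8-(methoxymethoxy)-2,2-dimethyl-6-(2-methylbut-3-en-2-yl)-2H-chromen-5-yl]propan-1-one (racemic) | COCOc1cc(OCOC)c(C(=O)CC(O)c2c(C(C)(C)C=C)cc(OCOC)c3OC(C)(C)C=Cc23)c(O)c1CC=C(C)C
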